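All runs come from a simulation for an exercise; noise was put on by code.

With 3.00 coupling partner per substrate charged, plain one-to-one coupling cannot stop at 64.6% in the epsilon run, yet the readings level off there, so some other reaction is consuming a reagent.

| flask | substrate | coupling partner | temperature | remark | time |
|---|---|---|---|---|---|
| eta | 10 mM | 7.5 mM | −5 °C | run made earlier |  |
| epsilon | 10 mM | 30 mM | 12 °C | run made earlier |  |
| beta | 20 mM | 15 mM | −5 °C | run made earlier |  |
| summer | 10 mM | 15.0 mM | 25 °C |  | 2.5 min |
| dawn | 10 mM | 15.0 mM | 0 °C |  | 2.5 min |

- eta (time / min: target / %): 2.00: 15.7; 4.00: 20.1; 8.00: 29.0; 12.0: 32.1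
- epsilon (time / min: target / %): 1.50: 55.1; 3.00: 62.6; 5.00: 64.6; 6.00: 64.4
- beta (time / min: target / %): 4.00: 29.7; 6.00: 36.2; 12.0: 39.3

(scatter of a reading: 1 percentage point)

- the earlier runs were read with a standard deviation of 1 percentage point

* the flask with the highest amount of target, in percent of the substrate charged ("all alike" if they lie within 1.5 percentage points) (summer / dawn / all alike)
* final target, as a percentage of the substrate charged, in summer
* final target, as a percentage of the substrate charged, in dawn

Both new flasks hold 15.0 mM of coupling partner, so I first ask how long a substrate molecule waits for coupling at that charge. I call this the coupling time τ, the inverse of the pseudo-first-order rate constant for coupling at the charged partner level, 5.86 min. I read it from the first eta reading, scaled from 7.5 mM to 15.0 mM of partner, so it carries that reading's scatter and belongs to −5 °C, not to dawn's 0 °C.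

I take this τ from −5 °C as it stands for dawn, which gets 2.5 min, less than τ, so as my own rough reckoning I expect dawn to be unfinished, with about 34.8% target. The readings give me no τ at 25 °C, so I commit to no number for summer.

The forecast names summer as the richer flask, with 53% (47% to 59%) there and 31% (24% to 38%) in dawn, a little below my figure. Its ground is that “selectivity barely depends on temperature”.

The flasks give 34.7% in summer and 34.8% in dawn, so the answer is all alike. Summer stands 18 points below the forecast, and dawn lies within its range.

    substrate → side product A (k = 0.0195 s⁻¹, Ea = 88.0 kJ mol⁻¹)
    substrate + coupling partner → target (k = 1.31 L mol⁻¹ s⁻¹, Ea = 38.0 kJ mol⁻¹)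
    2 coupling partner → self-condensation product (k = 0.198 L mol⁻¹ s⁻¹, Ea = 50.0 kJ mol⁻¹)
    2 substrate → side product B (k = 1.00 L mol⁻¹ s⁻¹, Ea = 40.0 kJ mol⁻¹)
    (constants at 25 °C)

Reckoned with these constants, τ in summer is 0.848 min, shorter than the 5.86 min read from the eta run at −5 °C, and it stands beside 0.855 min for the lifetime of substrate against the step to side product A, and at 2.50 min summer holds 44.4% side product A beside 34.7% target. In dawn, 33.6% of the substrate is left at 2.50 min, target reaches 55.8% by 25.0 min, and the neighbour of dawn with 4.0 mM of substrate, which has the same partner charge and temperature, holds 41.1% target with 40% of its substrate left at 2.5 min.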